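all flasks: D 0.050 M (in portions, 2)

| charge | Z | E | temperature | remark | time |
|---|---|---|---|---|---|
| gamma | 0.075 M | 0.24 mM | −30 °C | run made earlier; portions every 80 s |  |
| zeta | 0.075 M | 1.1 mM | −8 °C | run made earlier; portions every 80 s |  |
| eta | 0.14 M | 1.6 mM | −30 °C | run made earlier; portions every 80 s |  |
| summer | 0.300 M | 0.40 mM |  | at −40 °C throughout; the portions of D follow each other after 80 s, the first at the start | 2.5 min |
| winter | 0.0750 M | 1.6 mM |  | at −40 °C until 30 s, from then on at 0 °C; the portions of D follow each other after 80 s, the first at the start | 2.5 min |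

| run | time / s | J / % | D / % |
|---|---|---|---|
| gamma | 10.0 | 3.0 | 45.1 |
| gamma | 20.0 | 5.9 | 42.2 |
| gamma | 30.0 | 7.6 | 38.1 |
| gamma | 40.0 | 9.4 | 34.5 |
| gamma | 50.0 | 10.4 | 30.9 |
| gamma | 60.0 | 11.1 | 27.3 |
| gamma | 80.0 | 12.7 | 20.9 |
| zeta | 10.0 | 17.1 | 0.5 |
| zeta | 12.0 | 13.7 | 0.5 |
| zeta | 15.0 | 10.2 | 0.6 |
| zeta | 25.0 | 3.9 | 0 |
| eta | 10.0 | 23.6 | 18.7 |
| eta | 20.0 | 30.7 | 0.3 |
| eta | 40.0 | 13.9 | 0.5 |
| eta | 80.0 | 3.2 | 0.7 |

(scatter of a reading: 0.3 percentage points)

* which one finishes higher in amount of J, in percent of the D charged ("neither" within 2 percentage points) (summer / winter / neither)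
* amount of J at the end, in percent of the D charged, summer
* amount of J at the end, in percent of the D charged, winter



In the eta run J falls from 30.7% at 20.0 s to 3.2% at 80.0 s, and in the zeta run from 17.1% at 10.0 s to 3.9% at 25.0 s, so J is being consumed. The forecast's scheme, which this reckoning shares, spends one Z to make J from D and a second Z to turn that J into waste. Winter warms to 0 °C at 30 s, and the zeta run, with the same D and Z at the colder −8 °C, gives a pessimistic clock for it: zeta's D is down to 0.5% at 10.0 s, and its J decays at 0.0961 s⁻¹, a half-life of 7.21 s. Winter has 50.0 s before its second portion, which is longer than that half-life, so the first portion should be paid for at two Z per D, leaving a reserve R of 0.0250 M.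

That reserve per D charged is the ceiling C, the most J the second portion can leave once the first is so paid, 50.0%. This is the bound from above. The portion equals the reserve, and each J lost costs a Z but no D, so Z is the limiting reagent, and if d is the D stranded when Z ends, the accounts of D and Z give J = C − 2d.

The bound from below computes just d. If formation holds at a steady rate v, taken as 0.00360 M s⁻¹ from zeta's turnover and winter's E, and if the decay constant at Z near R is zeta's doubled for the warming, as the forecast's 3.4 and 7 per molar and second suggest, integrating the loss takes 22.3% of R. So d comes to about 11.1% and J to about 27.7%, an estimate of the lower end of the bracket and not a proof of it. This reckoning offers no figure for summer.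

The forecast says winter, with summer at 11% and winter at 36%: “Z runs out, freezing J near 36%”. Its winter number stands above 27.7% and below 50.0%.

The flasks give winter ahead, summer at 8.63% and winter at 35.9%, between the same two figures.

    Z + E → ZE (k = 12.0 M⁻¹ s⁻¹, Ea = 42.0 kJ mol⁻¹)
    D + ZE → DZE (k = 390 M⁻¹ s⁻¹, Ea = 35.0 kJ mol⁻¹)
    DZE → G (k = 0.940 s⁻¹, Ea = 64.0 kJ mol⁻¹)
    G → E + J (k = 0.840 s⁻¹, Ea = 48.0 kJ mol⁻¹)
    Z + J → ZJ (k = 0.130 M⁻¹ s⁻¹, Ea = 53.0 kJ mol⁻¹)
    (constants at −40 °C)

Winter ends at 2.50 min with Z at 0% and D at 7.0%, and C less two such amounts is 36.0%. The neighbour flask, winter with E raised to 0.0040 M, keeps winter's D and Z and so its C. It ends with Z at 0% and D at 3.4%, which reckons to 43.2%, and the flask holds J at 43.2%.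

The runs come from a simulation from invented constants; scatter was added.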